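The indane is disconnected at C3–C3a. Until that bond exists, rings A and D are the same 3,5-dioxygenated phenyl group, so the target is an isomer of a 1,2,3,4-tetraaryl-1,3-butadiene: ring E on Cα, the twin aryl groups on C1 and C2, ring C with its ortho-hydroxyl on C3. In one operation, a chiral phosphoric acid bound to that hydroxyl puts a proton on C2 and lets the aryl group on C1 trap the ortho-quinone methide at C3, which closes ring B and sets C2 and C3. The precursor is the hexa-isopropyl ether of that diene with only the ring C ortho-hydroxyl free and C1 trans to ring C across C2=C3.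

Key step: step 13

Atom labels: indane numbering of the target is used for all compounds, open-chain ones included (C1 carries the exocyclic Cα=C1 alkene, C2 ring D, C3 ring C, ring A is C3a–C7a); the target is (1E,2S,3S), 2,3-trans.

The phosphoric acid enantiomer is chosen to give the (2S,3S) series.

Design of the precursor: the ring C para-oxygen is an isopropyl ether, so the acid has a single binding site. C2=C3 is built E, so the hydroxyl cannot hand its proton to Cα or add to C1 (the path to a 2H-chromene). This geometry is erased in the key step.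

Step 1
Reactants: 1 5-bromoresorcinol
Product: 2 1-bromo-3,5-diisopropoxybenzene
Conditions: i-PrBr (3 equiv), K2CO3, DMF, 60 °C
Reagents that add atoms: 2-bromopropane, CC(C)Br
Why: Williamson ether synthesis, in which both phenoxides are alkylated by excess secondary bromide in DMF while the aryl bromide is inert to carbonate.

Step 2
Reactants: 2 1-bromo-3,5-diisopropoxybenzene
Product: 4 (3,5-diisopropoxyphenyl)boronic acid, via (3,5-diisopropoxyphenyl)lithium 3 (not isolated)
Conditions: n-BuLi, THF, −78 °C; B(Oi-Pr)3, −78 °C to rt; 1 M HCl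
Reagents that add atoms: triisopropyl borate, CC(C)OB(OC(C)C)OC(C)C; water, O
Why: Bromine–lithium exchange at −78 °C outruns ortho-lithiation between the two ether groups, the aryllithium is trapped by the borate at the same temperature, and acidic hydrolysis frees the boronic acid (electrophilic borylation of an organolithium).

Step 3
Reactants: 5 vanillin
Product: 6 4-isopropoxy-3-methoxybenzaldehyde
Conditions: i-PrBr, K2CO3, DMF, 70 °C
Reagents that add atoms: 2-bromopropane, CC(C)Br
Why: Williamson ether synthesis at the only phenol, the isopropyl ether being chosen because boron trichloride later removes it beside a methyl ether.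

Step 4
Reactants: 6 4-isopropoxy-3-methoxybenzaldehyde
Product: 7 4-(2,2-dibromovinyl)-1-isopropoxy-2-methoxybenzene
Conditions: CBr4, PPh3, CH2Cl2, 0 °C
Reagents that add atoms: carbon tetrabromide, BrC(Br)(Br)Br
Why: Ramirez dibromo-olefination (first stage of the Corey–Fuchs sequence), in which the ylide Ph3P=CBr2 formed from CBr4 and PPh3 converts the aldehyde into the 1,1-dibromoalkene by a Wittig reaction.

Step 5
Reactants: 7 4-(2,2-dibromovinyl)-1-isopropoxy-2-methoxybenzene; 4 (3,5-diisopropoxyphenyl)boronic acid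
Product: 8 4-[(Z)-2-bromo-2-(3,5-diisopropoxyphenyl)vinyl]-1-isopropoxy-2-methoxybenzene (ring A trans to ring E, bromine cis to ring E)
Conditions: Pd2(dba)3 (tris(dibenzylideneacetone)dipalladium, 2.5 mol%), tri(2-furyl)phosphine (15 mol%), aq. Na2CO3, 1,4-dioxane, 65 °C
Reagents that add atoms: none
Why: Trans-selective Suzuki–Miyaura monocoupling of a 1,1-dibromoalkene, in which palladium inserts into the less hindered C–Br bond trans to ring E, so ring A ends up trans to ring E as in the target, while the weakly donating furylphosphine suppresses double coupling and alkyne formation.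

Step 6
Reactants: 8 4-[(Z)-2-bromo-2-(3,5-diisopropoxyphenyl)vinyl]-1-isopropoxy-2-methoxybenzene
Product: 9 2-[(E)-1-(3,5-diisopropoxyphenyl)-2-(4-isopropoxy-3-methoxyphenyl)vinyl]-4,4,5,5-tetramethyl-1,3,2-dioxaborolane (boron cis to ring E)
Conditions: B2pin2, PdCl2(PPh3)2 (3 mol%), PPh3 (6 mol%), KOPh, toluene, 50 °C
Reagents that add atoms: bis(pinacolato)diboron, CC1(C)OB(OC1(C)C)B1OC(C)(C)C(C)(C)O1
Why: Miyaura borylation of an alkenyl bromide under the phenoxide conditions used for alkenyl halides proceeds with retention, so boron takes the position cis to ring E.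

Step 7
Reactants: 10 2,4-dihydroxybenzaldehyde
Product: 11 2-hydroxy-4-isopropoxybenzaldehyde
Conditions: i-PrBr (1.3 equiv), KHCO3, KI (cat.), DMF, 60 °C
Reagents that add atoms: 2-bromopropane, CC(C)Br
Why: Regioselective Williamson alkylation, in which the 2-hydroxyl is held in a hydrogen bond to the aldehyde and is the weaker acid and nucleophile, so hydrogencarbonate and a small excess of bromide alkylate only the 4-hydroxyl.

Step 8
Reactants: 11 2-hydroxy-4-isopropoxybenzaldehyde
Product: 12 4-isopropoxy-2-[(triisopropylsilyl)oxy]benzaldehyde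
Conditions: TIPSCl, imidazole, DMAP (cat.), DMF, rt
Reagents that add atoms: chlorotriisopropylsilane, CC(C)[Si](Cl)(C(C)C)C(C)C
Why: Imidazole-promoted silylation of the remaining phenol, the triisopropylsilyl ether being chosen because it withstands the aqueous bases of the two couplings and keeps the ortho-oxygen from cyclising onto the dibromoalkene to a benzofuran.

Step 9
Reactants: 12 4-isopropoxy-2-[(triisopropylsilyl)oxy]benzaldehyde
Product: 13 [2-(2,2-dibromovinyl)-5-isopropoxyphenoxy]triisopropylsilane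
Conditions: CBr4, PPh3, Et3N, CH2Cl2, 0 °C
Reagents that add atoms: carbon tetrabromide, BrC(Br)(Br)Br
Why: Ramirez dibromo-olefination as in step 4, buffered with triethylamine so that the phosphorus bromide by-products do not attack the aryl silyl ether.

Step 10
Reactants: 13 [2-(2,2-dibromovinyl)-5-isopropoxyphenoxy]triisopropylsilane; 9 2-[(E)-1-(3,5-diisopropoxyphenyl)-2-(4-isopropoxy-3-methoxyphenyl)vinyl]-4,4,5,5-tetramethyl-1,3,2-dioxaborolane
Product: 14 (1Z,3Z)-2-bromo-3-(3,5-diisopropoxyphenyl)-4-(4-isopropoxy-3-methoxyphenyl)-1-[4-isopropoxy-2-(triisopropylsilyloxy)phenyl]buta-1,3-diene (bromine on C2 cis to ring C, C1 trans to ring C, ring E cis to C2)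
Conditions: Pd2(dba)3 (2.5 mol%), tri(2-furyl)phosphine (15 mol%), aq. K3PO4, THF, 60 °C
Reagents that add atoms: none
Why: Trans-selective Suzuki–Miyaura alkenyl–alkenyl coupling, in which the hindered boronate meets the most accessible C–Br bond of 13 and both partners react with retention, so C1 becomes trans to ring C, ring E stays cis to C2, and the crowded bromide left on C2 resists a second coupling.

Step 11
Reactants: 14 (1Z,3Z)-2-bromo-3-(3,5-diisopropoxyphenyl)-4-(4-isopropoxy-3-methoxyphenyl)-1-[4-isopropoxy-2-(triisopropylsilyloxy)phenyl]buta-1,3-diene; 4 (3,5-diisopropoxyphenyl)boronic acid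
Product: 15 (1E,3Z)-2,3-bis(3,5-diisopropoxyphenyl)-4-(4-isopropoxy-3-methoxyphenyl)-1-[4-isopropoxy-2-(triisopropylsilyloxy)phenyl]buta-1,3-diene (ring D cis to ring C on C2=C3, ring A trans to ring E on C1=Cα)
Conditions: Pd(OAc)2 (5 mol%), SPhos (10 mol%), K3PO4, toluene/H2O 10:1, 80 °C
Reagents that add atoms: none
Why: Suzuki–Miyaura coupling with retention at the remaining alkenyl bromide, an unhindered arylboronic acid and a dialkylbiarylphosphine ligand being used because the C2–Br bond is flanked by ring C and the triarylvinyl group.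

Step 12
Reactants: 15 (1E,3Z)-2,3-bis(3,5-diisopropoxyphenyl)-4-(4-isopropoxy-3-methoxyphenyl)-1-[4-isopropoxy-2-(triisopropylsilyloxy)phenyl]buta-1,3-diene
Product: 16 (1E,3Z)-2,3-bis(3,5-diisopropoxyphenyl)-1-(2-hydroxy-4-isopropoxyphenyl)-4-(4-isopropoxy-3-methoxyphenyl)buta-1,3-diene
Conditions: TBAF, AcOH (1.1 equiv each), THF, 0 °C, argon
Reagents that add atoms: none
Why: Fluoride cleavage of the aryl silyl ether, buffered with acetic acid so that neither phenoxide nor free acid is present in excess, leaves the isopropyl ethers and the diene untouched.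

Step 13
Reactants: 16 (1E,3Z)-2,3-bis(3,5-diisopropoxyphenyl)-1-(2-hydroxy-4-isopropoxyphenyl)-4-(4-isopropoxy-3-methoxyphenyl)buta-1,3-diene
Product: 18 (1E,2S,3S)-2-(3,5-diisopropoxyphenyl)-3-(2-hydroxy-4-isopropoxyphenyl)-4,6-diisopropoxy-1-(4-isopropoxy-3-methoxybenzylidene)indane, via ortho-quinone methide 17 (not isolated)
Conditions: 3,3'-bis(2,4,6-triisopropylphenyl)-1,1'-binaphthyl-2,2'-diyl hydrogen phosphate (10 mol%, the enantiomer that delivers (2S,3S)-18), toluene (0.02 M), 5 Å MS, 0 °C to rt, argon, dark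
Reagents that add atoms: none
Why: Proposed new method: the phosphoric acid hydrogen-bonds to the only free hydroxyl of 16 and passes its proton to C2, the β-carbon of the ring C styrene, which turns ring C into ortho-quinone methide 17 paired with the chiral phosphate; the 3,5-diisopropoxyphenyl group on C1 then attacks C3 with the carbon that is ortho to C1 and ortho/para to its two oxygens, and loss of a proton restores ring A and frees the catalyst. The closest known reaction type is the chiral-phosphoric-acid generation of ortho-quinone methides from ortho-hydroxystyrenes or ortho-hydroxybenzyl alcohols with enantioselective Friedel–Crafts capture by an electron-rich arene, here made intramolecular on a diene. Ring B closes 5-exo-trig, C3a adding to C3 of the exocyclic C3=C bond of the quinone methide, and no other five-membered closure onto C3 exists, so rings A and D are told apart by position. C3 is set by the catalyst, whose phosphate stays bound at the quinone methide oxygen and shields one face; C2 is set relative to C3 by the substrate, because protonation at C2 is reversible and the closure that puts ring D trans to ring C is the less crowded one, so both centres are fixed together at C–C bond formation. The step needs the proton on C2 and not on Cα or C1, and attack by ring A and not by ring E: the single hydroxyl places the acid beside C2, the E geometry of C2=C3 turns C1=Cα away from it, the phosphoric acid is too weak to protonate the ether-only ring E styrene on its own, and the ring A carbon is activated by two oxygens against one for ring E. The Cα=C1 geometry is not touched, so ring E stays cis to C2 as in the target.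

Step 14
Reactants: 18 (1E,2S,3S)-2-(3,5-diisopropoxyphenyl)-3-(2-hydroxy-4-isopropoxyphenyl)-4,6-diisopropoxy-1-(4-isopropoxy-3-methoxybenzylidene)indane
Product: 19 (1E,2S,3S)-2-(3,5-dihydroxyphenyl)-3-(2,4-dihydroxyphenyl)-1-(4-hydroxy-3-methoxybenzylidene)indane-4,6-diol (target)
Conditions: BCl3 (1 M in CH2Cl2, 15 equiv), CH2Cl2, −78 to 0 °C; then H2O
Reagents that add atoms: none
Why: Lewis-acid dealkylation, in which boron trichloride cleaves aryl isopropyl ethers through a secondary-cation-like pathway far faster than an aryl methyl ether, so all six isopropyl groups should leave at or below 0 °C while the ring E methoxy group, the exocyclic alkene and the untouched C2 and C3 stereocentres remain.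

Compound list
1 | 5-bromoresorcinol | Oc1cc(O)cc(Br)c1 | starting material
2 | 1-bromo-3,5-diisopropoxybenzene | CC(C)Oc1cc(Br)cc(OC(C)C)c1 | intermediate
3 | (3,5-diisopropoxyphenyl)lithium | [Li]c1cc(OC(C)C)cc(OC(C)C)c1 | intermediate (not isolated)
4 | (3,5-diisopropoxyphenyl)boronic acid | OB(O)c1cc(OC(C)C)cc(OC(C)C)c1 | intermediate
5 | vanillin | COc1cc(C=O)ccc1O | starting material
6 | 4-isopropoxy-3-methoxybenzaldehyde | COc1cc(C=O)ccc1OC(C)C | intermediate
7 | 4-(2,2-dibromovinyl)-1-isopropoxy-2-methoxybenzene | COc1cc(C=C(Br)Br)ccc1OC(C)C | intermediate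
8 | 4-[(Z)-2-bromo-2-(3,5-diisopropoxyphenyl)vinyl]-1-isopropoxy-2-methoxybenzene | COc1cc(/C=C(\Br)c2cc(OC(C)C)cc(OC(C)C)c2)ccc1OC(C)C | intermediate
9 | 2-[(E)-1-(3,5-diisopropoxyphenyl)-2-(4-isopropoxy-3-methoxyphenyl)vinyl]-4,4,5,5-tetramethyl-1,3,2-dioxaborolane | COc1cc(/C=C(\B2OC(C)(C)C(C)(C)O2)c2cc(OC(C)C)cc(OC(C)C)c2)ccc1OC(C)C | intermediate
10 | 2,4-dihydroxybenzaldehyde | O=Cc1ccc(O)cc1O | starting material
11 | 2-hydroxy-4-isopropoxybenzaldehyde | CC(C)Oc1ccc(C=O)c(O)c1 | intermediate
12 | 4-isopropoxy-2-[(triisopropylsilyl)oxy]benzaldehyde | CC(C)Oc1ccc(C=O)c(O[Si](C(C)C)(C(C)C)C(C)C)c1 | intermediate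
13 | [2-(2,2-dibromovinyl)-5-isopropoxyphenoxy]triisopropylsilane | CC(C)Oc1ccc(C=C(Br)Br)c(O[Si](C(C)C)(C(C)C)C(C)C)c1 | intermediate
14 | (1Z,3Z)-2-bromo-3-(3,5-diisopropoxyphenyl)-4-(4-isopropoxy-3-methoxyphenyl)-1-[4-isopropoxy-2-(triisopropylsilyloxy)phenyl]buta-1,3-diene | CC(C)Oc1ccc(/C=C(\Br)/C(=C\c2ccc(OC(C)C)c(OC)c2)c2cc(OC(C)C)cc(OC(C)C)c2)c(O[Si](C(C)C)(C(C)C)C(C)C)c1 | intermediate
15 | (1E,3Z)-2,3-bis(3,5-diisopropoxyphenyl)-4-(4-isopropoxy-3-methoxyphenyl)-1-[4-isopropoxy-2-(triisopropylsilyloxy)phenyl]buta-1,3-diene | CC(C)Oc1ccc(/C=C(\c2cc(OC(C)C)cc(OC(C)C)c2)/C(=C\c2ccc(OC(C)C)c(OC)c2)c2cc(OC(C)C)cc(OC(C)C)c2)c(O[Si](C(C)C)(C(C)C)C(C)C)c1 | intermediate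
16 | (1E,3Z)-2,3-bis(3,5-diisopropoxyphenyl)-1-(2-hydroxy-4-isopropoxyphenyl)-4-(4-isopropoxy-3-methoxyphenyl)buta-1,3-diene (precursor of the key step) | CC(C)Oc1ccc(/C=C(\c2cc(OC(C)C)cc(OC(C)C)c2)/C(=C\c2ccc(OC(C)C)c(OC)c2)c2cc(OC(C)C)cc(OC(C)C)c2)c(O)c1 | intermediate
17 | 6-[(2S,3E)-2,3-bis(3,5-diisopropoxyphenyl)-4-(4-isopropoxy-3-methoxyphenyl)but-3-en-1-ylidene]-3-isopropoxycyclohexa-2,4-dien-1-one (ortho-quinone methide, productive C2 epimer, geometry of the quinone methide C=C not defined) | O=C1C=C(OC(C)C)C=CC1=C[C@@H](c1cc(OC(C)C)cc(OC(C)C)c1)/C(=C\c1ccc(OC(C)C)c(OC)c1)c1cc(OC(C)C)cc(OC(C)C)c1 | intermediate (not isolated)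
18 | (1E,2S,3S)-2-(3,5-diisopropoxyphenyl)-3-(2-hydroxy-4-isopropoxyphenyl)-4,6-diisopropoxy-1-(4-isopropoxy-3-methoxybenzylidene)indane | COc1cc(/C=C2/c3cc(OC(C)C)cc(OC(C)C)c3[C@H](c3ccc(OC(C)C)cc3O)[C@H]2c2cc(OC(C)C)cc(OC(C)C)c2)ccc1OC(C)C | intermediate
19 | (1E,2S,3S)-2-(3,5-dihydroxyphenyl)-3-(2,4-dihydroxyphenyl)-1-(4-hydroxy-3-methoxybenzylidene)indane-4,6-diol | COc1cc(/C=C2/c3cc(O)cc(O)c3[C@H](c3ccc(O)cc3O)[C@H]2c2cc(O)cc(O)c2)ccc1O | target

Total step count: 14.
Longest linear sequence: 9 steps (from 5 through steps 3, 4, 5, 6, 10, 11, 12, 13, 14; the same length from 1 through steps 1, 2, 5, 6, 10, 11, 12, 13, 14).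

Steps most likely to fail

Step 13. The phosphate may discriminate the two faces of C3 poorly, or the acid may be too weak to turn over. The fallback sets out from 16 and returns at 18. 16 is closed without asymmetric induction by an achiral Brønsted acid (diphenyl hydrogen phosphate or CF3CO2H, CH2Cl2, −20 °C), an ordinary acid-promoted Friedel–Crafts cyclisation of an electron-rich styrene onto a dialkoxyarene. This should give 18 as the racemate, that is together with its enantiomer (1E,2R,3R)-2-(3,5-diisopropoxyphenyl)-3-(2-hydroxy-4-isopropoxyphenyl)-4,6-diisopropoxy-1-(4-isopropoxy-3-methoxybenzylidene)indane F1. The single phenol, which sits next to C3, is acylated with (1S)-camphanic chloride (Et3N, DMAP, CH2Cl2) to give the (1S,4R)-camphanate of 18 F2 and the (1S,4R)-camphanate of the enantiomer F3. These diastereomers are separated by chromatography or crystallisation, and LiOH in THF/water at 0 °C cleaves the aryl ester of F2 and returns 18.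

Step 10. Loss of boron from the hindered alkenylboronate may outrun transmetalation, and the aqueous base may dehydrobrominate the dibromoalkene. The fallback sets out from 8 and returns at 14. 8 is stannylated with Me3SnSnMe3 and Pd(PPh3)4 in toluene at 100 °C to give trimethyl[(Z)-1-(3,5-diisopropoxyphenyl)-2-(4-isopropoxy-3-methoxyphenyl)vinyl]stannane F4. F4 is joined to 13 in a trans-selective Stille coupling (Pd2(dba)3, tri(2-furyl)phosphine, CuI, DMF, 50 °C); no base or water is present, so both loss pathways are closed, and the product is 14.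

Step 11. Oxidative addition and transmetalation at the crowded C2–Br bond may be slow enough for hydrodebromination or migration of palladium onto a neighbouring ring to take over. The fallback sets out from 13 and returns at 18; it attaches ring D before the diene is assembled.
- 13 is arylated with 4 under the conditions of step 5 to give {2-[(Z)-2-bromo-2-(3,5-diisopropoxyphenyl)vinyl]-5-isopropoxyphenoxy}triisopropylsilane F5.
- F5 is coupled with boronate 9 (Pd(OAc)2, SPhos, K3PO4, toluene/H2O, 90 °C) to give (1Z,3Z)-2,3-bis(3,5-diisopropoxyphenyl)-4-(4-isopropoxy-3-methoxyphenyl)-1-[4-isopropoxy-2-(triisopropylsilyloxy)phenyl]buta-1,3-diene F6, the C2=C3 geometric isomer of 15.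
- TBAF/AcOH frees (1Z,3Z)-2,3-bis(3,5-diisopropoxyphenyl)-1-(2-hydroxy-4-isopropoxyphenyl)-4-(4-isopropoxy-3-methoxyphenyl)buta-1,3-diene F7, the isomer of 16.
- F7 is used in step 13 without storage, because in this geometry the hydroxyl can reach C1=Cα. Protonation at C2 erases the C2=C3 geometry, so F7 gives the same quinone methide 17 and the route is rejoined at 18.

Further compounds
F1 | step 13 | (1E,2R,3R)-2-(3,5-diisopropoxyphenyl)-3-(2-hydroxy-4-isopropoxyphenyl)-4,6-diisopropoxy-1-(4-isopropoxy-3-methoxybenzylidene)indane (enantiomer of 18) | COc1cc(/C=C2/c3cc(OC(C)C)cc(OC(C)C)c3[C@@H](c3ccc(OC(C)C)cc3O)[C@@H]2c2cc(OC(C)C)cc(OC(C)C)c2)ccc1OC(C)C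
F2 | step 13 | (1S,4R)-camphanate of 18 at the ring C hydroxyl | COc1cc(/C=C2/c3cc(OC(C)C)cc(OC(C)C)c3[C@H](c3ccc(OC(C)C)cc3OC(=O)[C@]34OC(=O)[C@](C)(CC3)C4(C)C)[C@H]2c2cc(OC(C)C)cc(OC(C)C)c2)ccc1OC(C)C
F3 | step 13 | (1S,4R)-camphanate of F1 at the ring C hydroxyl | COc1cc(/C=C2/c3cc(OC(C)C)cc(OC(C)C)c3[C@@H](c3ccc(OC(C)C)cc3OC(=O)[C@]34OC(=O)[C@](C)(CC3)C4(C)C)[C@@H]2c2cc(OC(C)C)cc(OC(C)C)c2)ccc1OC(C)C
F4 | step 10 | trimethyl[(Z)-1-(3,5-diisopropoxyphenyl)-2-(4-isopropoxy-3-methoxyphenyl)vinyl]stannane | COc1cc(/C=C(\[Sn](C)(C)C)c2cc(OC(C)C)cc(OC(C)C)c2)ccc1OC(C)C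
F5 | step 11 | {2-[(Z)-2-bromo-2-(3,5-diisopropoxyphenyl)vinyl]-5-isopropoxyphenoxy}triisopropylsilane | CC(C)Oc1ccc(/C=C(\Br)c2cc(OC(C)C)cc(OC(C)C)c2)c(O[Si](C(C)C)(C(C)C)C(C)C)c1
F6 | step 11 | (1Z,3Z)-2,3-bis(3,5-diisopropoxyphenyl)-4-(4-isopropoxy-3-methoxyphenyl)-1-[4-isopropoxy-2-(triisopropylsilyloxy)phenyl]buta-1,3-diene | CC(C)Oc1ccc(/C=C(/c2cc(OC(C)C)cc(OC(C)C)c2)\C(=C/c2ccc(OC(C)C)c(OC)c2)c2cc(OC(C)C)cc(OC(C)C)c2)c(O[Si](C(C)C)(C(C)C)C(C)C)c1
F7 | step 11 | (1Z,3Z)-2,3-bis(3,5-diisopropoxyphenyl)-1-(2-hydroxy-4-isopropoxyphenyl)-4-(4-isopropoxy-3-methoxyphenyl)buta-1,3-diene | CC(C)Oc1ccc(/C=C(/c2cc(OC(C)C)cc(OC(C)C)c2)\C(=C/c2ccc(OC(C)C)c(OC)c2)c2cc(OC(C)C)cc(OC(C)C)c2)c(O)c1
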